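The runs were generated by integration on assumed constants; the scatter is artificial.

4 questions stand on the flask, and one number carries the late ones.

the same everywhere: gas 73 mM (held)

| run | starting material | first nucleophile | remark | time |
|---|---|---|---|---|
| dusk | 0.75 M | 3 M | run made earlier |  |
| spring | 1.1 M | 3 M | run made earlier |  |
| flask | 1.5 M | 3.00 M |  | 6.0 min |

| run | time / min | target / % | other capture product / % | starting material / % |
|---|---|---|---|---|
| dusk | 0.250 | 23 | 31 | 29 |
| dusk | 0.500 | 31 | 37 | 11 |
| dusk | 1.00 | 32 | 48 | 0 |
| dusk | 2.00 | 31 | 47 | 0 |
| dusk | 4.00 | 33 | 44 | 3 |
| spring | 0.250 | 22 | 28 | 34 |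
| spring | 0.500 | 30 | 38 | 12 |
| spring | 1.00 | 32 | 43 | 0 |
| spring | 2.00 | 35 | 45 | 0 |
| spring | 4.00 | 36 | 43 | 0 |

(each reading ± 1.5 percentage points)

- share of target in target plus other capture product at 0.60 s
- share of target in target plus other capture product at 15 s
- share of target in target plus other capture product at 6.0 min
- which of target and other capture product there is more of at 6.0 min

- at the start none of the gas is in solution

What do the runs hold steady? The share of target at 4.00 min reads 42.9% in dusk and 45.6% in spring, though spring charges 1.1 M of starting material against 0.75 M.

Who makes what? I take the target as capture by the first nucleophile and the other capture product as capture by what the dissolved gas supplies. Dusk and spring both have 3 M and 73 mM, so they cannot test this.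

Then what do you carry? The capture ratio, a selectivity factor at gas held at 73 mM: late target over late other capture product, divided by charged c(first nucleophile). Pooling the readings at 2.00 min and 4.00 min of both runs gives 0.251 M⁻¹.

And the flask at 6.0 min? With 3.00 M, the ratio is 0.753, so the other capture product leads, and the share is 43.0%.

But the early time? The half-life of starting material read from dusk is 0.140 min, far longer than 0.01 min, so the first product is being made there, starting from no gas in solution. On my assignment the share at 0.60 s stands above 43.0%, by an amount the runs do not show.

The forecast says 25%, 43% and 45%, with other capture product ahead, and takes target as gas capture; early, “the share is lower and poorly constrained”.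

The flask gives 62.0%, 45.1% and 42.5%, with other capture product ahead, 44.1% against 32.7%. The forecast and the flask part at 0.60 s, by 37 percentage points.

    starting material → intermediate (k = 0.0740 s⁻¹)
    first nucleophile + intermediate → target (k = 2.20 M⁻¹ s⁻¹)
    second nucleophile + intermediate → other capture product (k = 160 M⁻¹ s⁻¹)
    intermediate → solvolysis product (k = 4.30 s⁻¹)
    second nucleophile → decomposed reagent (k = 0.280 s⁻¹)
    gas ⇌ second nucleophile, rate k6*(csat - [second nucleophile]) (kL = 1.90 s⁻¹)

The flask's end amounts, 32.7% of target and 44.1% of other capture product, give a capture ratio of 0.247 M⁻¹ against the 0.251 M⁻¹ read from the runs. The neighbouring flask charges 0.75 M of first nucleophile, with everything else as in the flask. The capture ratio makes that 0.188, a share of 15.8%. The neighbouring flask shows 16.1% at 6.0 min, with 56.9% of other capture product and 10.9% of target.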